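Of the constants of this system you have none yet, so start from the one the readings give directly: the end ratio, [isomer of the product A]/[target] where a flask stops changing. The flasks and the questions are these.

in all of them: starting material 0.40 M
- Monday's: free catalyst 4 mol%; temperature 89 °C; run made earlier
- Thursday's: free catalyst 8.9 mol%; temperature 130 °C; run made earlier
- ash: free catalyst 5.9 mol%; temperature 70 °C; time 15 d
- maple: free catalyst 5.9 mol%; temperature 120 °C; time 15 d
- birch: free catalyst 5.9 mol%; temperature 145 °C; time 15 d
- elm: free catalyst 5.9 mol%; temperature 95 °C; time 15 d
Monday's run (percent of the starting material charged)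

| time / d | target / % | isomer of the product A / % |
|---|---|---|
| 0.500 | 13.8 | 18.4 |
| 1.04 | 15.9 | 26.0 |
| 1.67 | 16.4 | 28.7 |
| 3.00 | 17.4 | 32.2 |
| 6.00 | 17.3 | 31.7 |

Thursday's run (percent of the starting material charged)

| time / h | target / % | isomer of the product A / % |
|---|---|---|
| 1.50 | 6.5 | 15.4 |
| 5.00 | 6.7 | 15.9 |
| 10.0 | 6.2 | 16.0 |
| 12.0 | 6.1 | 14.8 |
| 20.0 | 6.1 | 16.4 |

(readings scatter by 0.5 percentage points)
1. which flask leads in share of target in all that became target or isomer of the product A or isomer of the product B ("all alike" within 1.5 percentage points) (ash / maple / birch / elm / all alike)
2. share of target in all that became target or isomer of the product A or isomer of the product B, ash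
3. share of target in all that became target or isomer of the product A or isomer of the product B, maple
4. share of target in all that became target or isomer of the product A or isomer of the product B, birch
5. share of target in all that became target or isomer of the product A or isomer of the product B, elm
- the earlier runs were read with a standard deviation of 0.5 percentage points

Isomer of the product B was never read, so I first reckon the share as one over one plus the end ratio, leaving isomer of the product B out.

You can get Monday's end ratio in two ways that share no reading. Monday's last two readings give 1.84. The readings up to 1.67 d give ratios of 1.33, 1.64 and 1.75, at nearly even spacing. Take the last ratio as a first answer, add the next step, shrunk as the last one shrank, and go round again. The steps sum to 1.82. The two part by 1.15%, which is less than the 2.89% that the scatter makes of a target reading, so I trust this ratio as one of thermodynamic rather than kinetic control. The same steps give a relaxation half-life of 0.452 d on Monday, far shorter than the 15 d allowed, though that half-life was read hotter than ash.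

Thursday's readings together give 2.48. A van't Hoff line through both ratios then has an enthalpy of 8.86 kJ mol⁻¹. It puts the end ratio at 70 °C, the number you should carry, at 1.56. My shares before isomer of the product B is counted are 39.0% for ash, 34.1% for elm, 30.1% for maple and 26.8% for birch.

The forecast names ash, with 34%, 26%, 23% and 29.5% for ash, maple, birch and elm, holding that “Both runs flatten out, so they show equilibrium rather than kinetics”.

The flasks put ash first, with 35.8% there, 31.6% in elm, 28.2% in maple and 25.6% in birch. Ash stands 3.2 points below my share, and birch 1.2 points below.

    starting material + free catalyst ⇌ target + free catalyst, rate k1*[starting material]*[free catalyst] forward; the back reaction follows from the equilibrium constant (K = 0.970, k = 0.590 M⁻¹ h⁻¹, Ea = 86.0 kJ mol⁻¹, ΔH = −45.0 kJ mol⁻¹)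
    isomer of the product B + free catalyst ⇌ starting material + free catalyst, rate k2*[free catalyst]*[isomer of the product B] forward; the back reaction follows from the equilibrium constant (k = 2.40 M⁻¹ h⁻¹, Ea = 86.0 kJ mol⁻¹)
    target + free catalyst ⇌ isomer of the product A + free catalyst, rate k3*[free catalyst]*[target] forward; the back reaction follows from the equilibrium constant (K = 1.60, k = 3.00 M⁻¹ h⁻¹, Ea = 88.0 kJ mol⁻¹, ΔH = 8.00 kJ mol⁻¹)
    starting material + free catalyst → spent catalyst (k = 0.0210 M⁻¹ h⁻¹, Ea = 89.0 kJ mol⁻¹)
    isomer of the product A ⇌ isomer of the product B (K = 0.120, k = 0.0140 h⁻¹, Ea = 120 kJ mol⁻¹, ΔH = −1.00 kJ mol⁻¹)
    (constants at 70 °C)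

Ash ends at a ratio of 1.60 against the carried 1.56. What the temperature does to the path from target to isomer of the product A is the largest single effect on the gap between birch and ash: without it, birch minus ash goes from −10 points to 4.8 points. The return from isomer of the product A to target needs free catalyst, and ash ends with 35.4% of its charge free. The same flask charged with 1.5 mol% of free catalyst ends at a ratio of 1.39, below the carried value, with a share of 39.0%.

The data are simulated for substances that don't exist; the scatter is artificial.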